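**Retrosynthetic overview**

1. The target comes from eremophil-11-ene-3α,8α,9α-triol by acylation of the two equatorial hydroxyls (O3, O9) with hex-2-ynoic acid and Lindlar reduction; the axial 8α-OH comes from the 8-ketone by bulky-hydride reduction.
2. The strategy rests on ring B (C5–C10): C7 carries the isopropenyl group (C11–C13) beside the C8 carbinol, a homoallylic alcohol of the isopulegol kind. The C7–C8 bond and the C11=C12 alkene are therefore made together by a carbonyl-ene reaction between a C8 aldehyde and a prenyl group on C5. Ring B is closed last, on a finished ring A.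
3. The α-silyloxy aldehyde comes from a C9 aldehyde on C10 plus a formyl-anion equivalent (1,3-dithiane, Felkin–Anh control); the C9 aldehyde comes from a C10 ketone by methoxymethylene Wittig homologation.
4. C4 and the quaternary C5 come from (R)-4-silyloxy-2-methylcyclohex-2-enone by methylcuprate addition and prenylation of the enolate. Ring A is bought as 1,4-dioxaspiro[4.5]dec-6-en-8-one and made chiral at C3 by asymmetric transfer hydrogenation.

Key step: step 12

Remark: eremophilane numbering is used throughout (ring A: C1–C5 and C10; ring B: C5–C10; C14 on C5, C15 on C4, C11–C13 on C7), β means the face of the C14 methyl, and 1,4-dioxaspiro[4.5]dec-6-en-8-one is taken as a purchasable building block.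

**Route**

Step 1
Reactants: 1 1,4-dioxaspiro[4.5]dec-6-en-8-one
Product: 2 (8R)-1,4-dioxaspiro[4.5]dec-6-en-8-ol
Conditions: RuCl(p-cymene)[(R,R)-TsDPEN] (1 mol %), KOH (cat.), i-PrOH, rt
Reagents that add atoms: none
Why: Noyori asymmetric transfer hydrogenation reduces the enone carbonyl 1,2-selectively, and the (R,R) ligand is expected to give the (R)-carbinol (future C3) by analogy with aryl ketones, the C=C taking the role of the arene.

Step 2
Reactants: 2 (8R)-1,4-dioxaspiro[4.5]dec-6-en-8-ol
Product: 3 tert-butyl{[(8R)-1,4-dioxaspiro[4.5]dec-6-en-8-yl]oxy}dimethylsilane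
Conditions: TBSCl, imidazole, DMF, rt
Reagents that add atoms: tert-butyldimethylsilyl chloride, CC(C)(C)[Si](C)(C)Cl
Why: Imidazole-assisted silylation of a secondary allylic alcohol is routine and does not touch the stereocenter.

Step 3
Reactants: 3 tert-butyl{[(8R)-1,4-dioxaspiro[4.5]dec-6-en-8-yl]oxy}dimethylsilane
Product: 4 (4R)-4-[(tert-butyldimethylsilyl)oxy]cyclohex-2-en-1-one
Conditions: PPTS (cat.), acetone–H2O, 60 °C
Reagents that add atoms: water, O
Why: Mild acid-catalysed acetal hydrolysis unveils the enone, while the secondary silyl ether and the carbinol center should survive PPTS.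

Step 4
Reactants: 4 (4R)-4-[(tert-butyldimethylsilyl)oxy]cyclohex-2-en-1-one
Product: 5 (4R)-4-[(tert-butyldimethylsilyl)oxy]-2-iodocyclohex-2-en-1-one
Conditions: I2, pyridine–CH2Cl2 (1:1), 0 °C → rt
Reagents that add atoms: iodine, II
Why: α-Iodination of an enone by conjugate addition of pyridine, iodination of the enolate and elimination (Baylis–Hillman-type α-halogenation) places iodine on C2 only.

Step 5
Reactants: 5 (4R)-4-[(tert-butyldimethylsilyl)oxy]-2-iodocyclohex-2-en-1-one
Product: 6 (4R)-4-[(tert-butyldimethylsilyl)oxy]-2-methylcyclohex-2-en-1-one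
Conditions: SnMe4, PdCl2(PhCN)2 (5 mol %), AsPh3, CuI, NMP, 80 °C
Reagents that add atoms: tetramethylstannane, C[Sn](C)(C)C
Why: Stille coupling of the α-iodoenone under neutral conditions installs the methyl that becomes C14 without a base that could eliminate the γ-silyloxy group.

Step 6
Reactants: 6 (4R)-4-[(tert-butyldimethylsilyl)oxy]-2-methylcyclohex-2-en-1-one; 7 1-bromo-3-methylbut-2-ene (prenyl bromide)
Product: 9 (2R,3R,4R)-4-[(tert-butyldimethylsilyl)oxy]-2,3-dimethyl-2-(3-methylbut-2-en-1-yl)cyclohexan-1-one, via lithium enolate 8 (not isolated)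
Conditions: MeLi, CuI, Et2O, 0 °C; 6, −78 → −20 °C; then 7, DMPU, THF, −20 °C → rt
Reagents that add atoms: lithium dimethylcuprate, [Li+].C[Cu-]C
Why: Conjugate addition of Me2CuLi occurs anti to the γ-silyloxy group (C4 methyl trans to O3), and the regiodefined tetrasubstituted enolate 8 should be C-alkylated anti to the adjacent pseudoaxial C4 methyl (A(1,2) strain), giving the quaternary C5 with cis-vicinal methyls as in the classical alkylation of 2,3-dimethylcyclohexanone enolates.

Step 7
Reactants: 9 (2R,3R,4R)-4-[(tert-butyldimethylsilyl)oxy]-2,3-dimethyl-2-(3-methylbut-2-en-1-yl)cyclohexan-1-one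
Product: 10 tert-butyl{[(1R,2R,3R)-4-(methoxymethylidene)-2,3-dimethyl-3-(3-methylbut-2-en-1-yl)cyclohexyl]oxy}dimethylsilane (E/Z mixture)
Conditions: Ph3P(CH2OMe)Cl, KOt-Bu, THF, 0 °C → 50 °C
Reagents that add atoms: (methoxymethyl)triphenylphosphonium chloride, COC[P+](c1ccccc1)(c1ccccc1)c1ccccc1.[Cl-]
Why: Wittig methoxymethylenation with a small non-stabilised ylide is a standard one-carbon homologation of hindered α-quaternary cyclohexanones; no stereocenter is affected and the enol ether geometry is irrelevant.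

Step 8
Reactants: 10 tert-butyl{[(1R,2R,3R)-4-(methoxymethylidene)-2,3-dimethyl-3-(3-methylbut-2-en-1-yl)cyclohexyl]oxy}dimethylsilane
Product: 11 (1R,2R,3R,4R)-4-[(tert-butyldimethylsilyl)oxy]-2,3-dimethyl-2-(3-methylbut-2-en-1-yl)cyclohexane-1-carbaldehyde
Conditions: 1 M aq. HCl–THF (1:4), 0 °C → rt, short contact
Reagents that add atoms: water, O
Why: Enol ether hydrolysis (protonation at C10, hydration of the oxocarbenium ion) gives the aldehyde, and the proton should enter axially on the α-face, anti to the axial C14 methyl, so that the formyl group ends up equatorial and cis to C14 (10α-H), which is also expected to be the more stable epimer.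

Step 9
Reactants: 11 (1R,2R,3R,4R)-4-[(tert-butyldimethylsilyl)oxy]-2,3-dimethyl-2-(3-methylbut-2-en-1-yl)cyclohexane-1-carbaldehyde; 12 1,3-dithiane
Product: 13 (S)-{(1R,2R,3R,4R)-4-[(tert-butyldimethylsilyl)oxy]-2,3-dimethyl-2-(3-methylbut-2-en-1-yl)cyclohexyl}(1,3-dithian-2-yl)methanol
Conditions: 12, n-BuLi, THF, −30 °C; then 11, −78 °C; then H2O
Reagents that add atoms: none
Why: Corey–Seebach addition of 2-lithio-1,3-dithiane to the α-branched aldehyde should follow the Felkin–Anh model with the quaternary C5 as the large group anti to the nucleophile, which gives the (S)-carbinol at C9.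

Step 10
Reactants: 13 (S)-{(1R,2R,3R,4R)-4-[(tert-butyldimethylsilyl)oxy]-2,3-dimethyl-2-(3-methylbut-2-en-1-yl)cyclohexyl}(1,3-dithian-2-yl)methanol
Product: 14 tert-butyl{(S)-[(1R,2R,3R,4R)-4-[(tert-butyldimethylsilyl)oxy]-2,3-dimethyl-2-(3-methylbut-2-en-1-yl)cyclohexyl](1,3-dithian-2-yl)methoxy}dimethylsilane
Conditions: TBSOTf, 2,6-lutidine, CH2Cl2, 0 °C
Reagents that add atoms: tert-butyldimethylsilyl trifluoromethanesulfonate, CC(C)(C)[Si](C)(C)OS(=O)(=O)C(F)(F)F
Why: A silyl triflate with a hindered pyridine base silylates hindered secondary alcohols reliably and changes no stereocenter.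

Step 11
Reactants: 14 tert-butyl{(S)-[(1R,2R,3R,4R)-4-[(tert-butyldimethylsilyl)oxy]-2,3-dimethyl-2-(3-methylbut-2-en-1-yl)cyclohexyl](1,3-dithian-2-yl)methoxy}dimethylsilane
Product: 15 (2S)-2-[(tert-butyldimethylsilyl)oxy]-2-[(1R,2R,3R,4R)-4-[(tert-butyldimethylsilyl)oxy]-2,3-dimethyl-2-(3-methylbut-2-en-1-yl)cyclohexyl]acetaldehyde
Conditions: MeI (excess), CaCO3, MeCN–H2O (4:1), 45 °C
Reagents that add atoms: water, O
Why: S-Methylation of the dithiane and hydrolysis of the sulfonium salt (Corey–Seebach unmasking) frees the aldehyde under buffered conditions that should leave the silyl ethers, the trisubstituted alkene and the α-stereocenter intact.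

Step 12
Reactants: 15 (2S)-2-[(tert-butyldimethylsilyl)oxy]-2-[(1R,2R,3R,4R)-4-[(tert-butyldimethylsilyl)oxy]-2,3-dimethyl-2-(3-methylbut-2-en-1-yl)cyclohexyl]acetaldehyde
Product: 16 3α,9α-bis[(tert-butyldimethylsilyl)oxy]eremophil-11-en-8β-ol (trans-decalin; 4β,5β-dimethyl, 7α-isopropenyl, 10α-H)
Conditions: Me2AlCl (1.5 equiv), CH2Cl2, −78 → −40 °C; then cold 1 M aq. HCl
Reagents that add atoms: none
Why: Me2AlCl binds the aldehyde oxygen, C7 of the trisubstituted alkene attacks C8 while positive charge builds at C11, and a hydrogen of the C12 methyl passes to oxygen through a six-membered array (intramolecular carbonyl-ene reaction of type 1), after which the aluminium alkoxide loses methane so that no free acid remains to ionise the product. The closest known reaction is the Lewis-acid-induced cyclisation of citronellal to isopulegol and the related Me2AlCl-promoted ene cyclisations of 6-methylhept-5-enals. Ring B (C5–C10) closes in a 6-exo fashion with respect to the carbonyl group through a chair that is fused trans to ring A, because both reacting arms sit equatorial on C5 and C10. C7 is set by this chair, since the developing C11 unit must be equatorial (α) to avoid a 1,3-diaxial clash with the axial C14 methyl on C5; C8 is expected to carry an equatorial (β) oxygen trans to the isopropenyl group, as in isopulegol, and is corrected in steps 13 and 14. The step needs the ene product instead of chloride capture at C11, methyl transfer from aluminium or loss of the α-silyloxy group, and the low temperature, the proton-scavenging Al–Me bond and the weakly coordinating silyl ether should secure this.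

Step 13
Reactants: 16 3α,9α-bis[(tert-butyldimethylsilyl)oxy]eremophil-11-en-8β-ol
Product: 17 3α,9α-bis[(tert-butyldimethylsilyl)oxy]eremophil-11-en-8-one
Conditions: Dess–Martin periodinane, NaHCO3, CH2Cl2, 0 °C → rt
Reagents that add atoms: none
Why: Dess–Martin oxidation under bicarbonate buffering gives the ketone without enolising C7, so the β,γ-unsaturated ketone should not slip into conjugation.

Step 14
Reactants: 17 3α,9α-bis[(tert-butyldimethylsilyl)oxy]eremophil-11-en-8-one
Product: 18 3α,9α-bis[(tert-butyldimethylsilyl)oxy]eremophil-11-en-8α-ol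
Conditions: LiBH(s-Bu)3, THF, −78 °C; then H2O
Reagents that add atoms: none
Why: The bulky hydride should attack the ring ketone from the equatorial direction (β-face), away from the axial hydrogens on C6 and C10, and so give the axial 8α-alcohol, as in the reduction of menthone to neomenthol.

Step 15
Reactants: 18 3α,9α-bis[(tert-butyldimethylsilyl)oxy]eremophil-11-en-8α-ol
Product: 19 eremophil-11-ene-3α,8α,9α-triol
Conditions: Bu4NF, THF, rt → 45 °C
Reagents that add atoms: none
Why: Fluoride cleaves both silyl ethers, and a silyl shift between O9 and O8 beforehand would be without consequence because every silyl group is removed.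

Step 16
Reactants: 19 eremophil-11-ene-3α,8α,9α-triol; 20 hex-2-ynoic acid
Product: 21 8α-hydroxyeremophil-11-ene-3α,9α-diyl bis(hex-2-ynoate)
Conditions: 20 (2.2 equiv), i-PrN=C=N-i-Pr, DMAP (cat.), CH2Cl2, −20 → 0 °C
Reagents that add atoms: none
Why: Steglich esterification should acylate the two equatorial hydroxyls at C3 and C9 faster than the axial C8 hydroxyl, which is flanked by C7 and C9, and the alkynoic acid is used because it cannot lose alkene geometry during acylation.

Step 17
Reactants: 21 8α-hydroxyeremophil-11-ene-3α,9α-diyl bis(hex-2-ynoate)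
Product: 22 8α-hydroxyeremophil-11-ene-3α,9α-diyl bis[(2Z)-hex-2-enoate] (CNP0420276.1)
Conditions: H2 (1 atm), Pd/CaCO3 poisoned with Pb(OAc)2, quinoline, EtOAc, rt, stopped after 2 equiv H2
Reagents that add atoms: none
Why: Lindlar semihydrogenation adds hydrogen syn to each ynoate to give the two (Z)-enoates, and the alkynes bind the poisoned palladium far better than the 1,1-disubstituted isopropenyl alkene, which should survive.

**Compound list**

1 | 1,4-dioxaspiro[4.5]dec-6-en-8-one | O=C1C=CC2(CC1)OCCO2 | starting material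
2 | (8R)-1,4-dioxaspiro[4.5]dec-6-en-8-ol | O[C@H]1C=CC2(CC1)OCCO2 | intermediate
3 | tert-butyl{[(8R)-1,4-dioxaspiro[4.5]dec-6-en-8-yl]oxy}dimethylsilane | CC(C)(C)[Si](C)(C)O[C@H]1C=CC2(CC1)OCCO2 | intermediate
4 | (4R)-4-[(tert-butyldimethylsilyl)oxy]cyclohex-2-en-1-one | CC(C)(C)[Si](C)(C)O[C@H]1C=CC(=O)CC1 | intermediate
5 | (4R)-4-[(tert-butyldimethylsilyl)oxy]-2-iodocyclohex-2-en-1-one | CC(C)(C)[Si](C)(C)O[C@H]1C=C(I)C(=O)CC1 | intermediate
6 | (4R)-4-[(tert-butyldimethylsilyl)oxy]-2-methylcyclohex-2-en-1-one | CC(C)(C)[Si](C)(C)O[C@H]1C=C(C)C(=O)CC1 | intermediate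
7 | 1-bromo-3-methylbut-2-ene (prenyl bromide) | CC(C)=CCBr | starting material
8 | lithium (3R,4R)-4-[(tert-butyldimethylsilyl)oxy]-2,3-dimethylcyclohex-1-en-1-olate (not isolated) | [Li]OC1=C(C)[C@@H](C)[C@H](O[Si](C)(C)C(C)(C)C)CC1 | intermediate
9 | (2R,3R,4R)-4-[(tert-butyldimethylsilyl)oxy]-2,3-dimethyl-2-(3-methylbut-2-en-1-yl)cyclohexan-1-one | CC(C)=CC[C@]1(C)[C@@H](C)[C@H](O[Si](C)(C)C(C)(C)C)CCC1=O | intermediate
10 | tert-butyl{[(1R,2R,3R)-4-(methoxymethylidene)-2,3-dimethyl-3-(3-methylbut-2-en-1-yl)cyclohexyl]oxy}dimethylsilane (E/Z mixture) | CC(C)=CC[C@]1(C)[C@@H](C)[C@H](O[Si](C)(C)C(C)(C)C)CCC1=COC | intermediate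
11 | (1R,2R,3R,4R)-4-[(tert-butyldimethylsilyl)oxy]-2,3-dimethyl-2-(3-methylbut-2-en-1-yl)cyclohexane-1-carbaldehyde | CC(C)=CC[C@]1(C)[C@@H](C)[C@H](O[Si](C)(C)C(C)(C)C)CC[C@H]1C=O | intermediate
12 | 1,3-dithiane | C1CSCSC1 | starting material
13 | (S)-{(1R,2R,3R,4R)-4-[(tert-butyldimethylsilyl)oxy]-2,3-dimethyl-2-(3-methylbut-2-en-1-yl)cyclohexyl}(1,3-dithian-2-yl)methanol | CC(C)=CC[C@]1(C)[C@@H](C)[C@H](O[Si](C)(C)C(C)(C)C)CC[C@H]1[C@H](O)C1SCCCS1 | intermediate
14 | tert-butyl{(S)-[(1R,2R,3R,4R)-4-[(tert-butyldimethylsilyl)oxy]-2,3-dimethyl-2-(3-methylbut-2-en-1-yl)cyclohexyl](1,3-dithian-2-yl)methoxy}dimethylsilane | CC(C)=CC[C@]1(C)[C@@H](C)[C@H](O[Si](C)(C)C(C)(C)C)CC[C@H]1[C@H](O[Si](C)(C)C(C)(C)C)C1SCCCS1 | intermediate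
15 | (2S)-2-[(tert-butyldimethylsilyl)oxy]-2-[(1R,2R,3R,4R)-4-[(tert-butyldimethylsilyl)oxy]-2,3-dimethyl-2-(3-methylbut-2-en-1-yl)cyclohexyl]acetaldehyde | CC(C)=CC[C@]1(C)[C@@H](C)[C@H](O[Si](C)(C)C(C)(C)C)CC[C@H]1[C@H](O[Si](C)(C)C(C)(C)C)C=O | intermediate
16 | 3α,9α-bis[(tert-butyldimethylsilyl)oxy]eremophil-11-en-8β-ol | C=C(C)[C@@H]1C[C@]2(C)[C@@H](C)[C@H](O[Si](C)(C)C(C)(C)C)CC[C@H]2[C@H](O[Si](C)(C)C(C)(C)C)[C@H]1O | intermediate
17 | 3α,9α-bis[(tert-butyldimethylsilyl)oxy]eremophil-11-en-8-one | C=C(C)[C@@H]1C[C@]2(C)[C@@H](C)[C@H](O[Si](C)(C)C(C)(C)C)CC[C@H]2[C@H](O[Si](C)(C)C(C)(C)C)C1=O | intermediate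
18 | 3α,9α-bis[(tert-butyldimethylsilyl)oxy]eremophil-11-en-8α-ol | C=C(C)[C@@H]1C[C@]2(C)[C@@H](C)[C@H](O[Si](C)(C)C(C)(C)C)CC[C@H]2[C@H](O[Si](C)(C)C(C)(C)C)[C@@H]1O | intermediate
19 | eremophil-11-ene-3α,8α,9α-triol | C=C(C)[C@@H]1C[C@]2(C)[C@@H](C)[C@H](O)CC[C@H]2[C@H](O)[C@@H]1O | intermediate
20 | hex-2-ynoic acid | CCCC#CC(=O)O | starting material
21 | 8α-hydroxyeremophil-11-ene-3α,9α-diyl bis(hex-2-ynoate) | C=C(C)[C@@H]1C[C@]2(C)[C@@H](C)[C@H](OC(=O)C#CCCC)CC[C@H]2[C@H](OC(=O)C#CCCC)[C@@H]1O | intermediate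
22 | 8α-hydroxyeremophil-11-ene-3α,9α-diyl bis[(2Z)-hex-2-enoate] (CNP0420276.1) | C=C(C)[C@@H]1C[C@]2(C)[C@@H](C)[C@H](OC(=O)/C=C\CCC)CC[C@H]2[C@H](OC(=O)/C=C\CCC)[C@@H]1O | target

**Step count**

Total step count: 17. Longest linear sequence: 17 steps (1 → 22).

**Steps most likely to fail**

1. Step 12 (key step). After C7–C8 bonding the cationic centre at C11 may be captured by chloride, the aluminium reagent may transfer a methyl group to the aldehyde, or the silyloxy group next to the activated carbonyl may be lost, instead of the hydrogen shift that completes the ene reaction. The fallback forms the same C7–C8 bond with a metalated nucleophile and sets out from aldehyde 15. Ene-type allylic chlorination of its prenyl group (N-chlorosuccinimide, PhSeCl cat., CH2Cl2) should give the transposed allylic chloride, (2S)-2-[(tert-butyldimethylsilyl)oxy]-2-[(1R,2R,3R,4R)-4-[(tert-butyldimethylsilyl)oxy]-2-(2-chloro-3-methylbut-3-en-1-yl)-2,3-dimethylcyclohexyl]acetaldehyde F1, as a mixture at the chlorine-bearing carbon. CrCl2 (LiI cat., THF–DMF, rt) should turn it into an allylic CrCl2 species that adds through C7 to the C8 aldehyde in a chair (intramolecular Nozaki–Hiyama allylation). This should give the same 7α-isopropenyl 8β-ol, so the route is rejoined at 16.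

2. Step 6. The alkylation of enolate 8 may show poor facial selectivity, because in the reactive half-chair the silyloxy group on C3 is axial and lies 1,3 to the incoming electrophile; O-alkylation may also compete. The fallback sets out from enone 6 and puts the C5 substituent on under ligand control. Me2CuLi is added as before, but the enolate is trapped on oxygen with allyl chloroformate to give allyl (3R,4R)-4-[(tert-butyldimethylsilyl)oxy]-2,3-dimethylcyclohex-1-en-1-yl carbonate F2. Decarboxylative Tsuji allylation with Pd2(dba)3 and (S)-t-BuPHOX (the ligand enantiomer that gives (S)-2-allyl-2-methylcyclohexanone, hence the same sense of attack at C5) should give (2R,3R,4R)-2-allyl-4-[(tert-butyldimethylsilyl)oxy]-2,3-dimethylcyclohexan-1-one F3. Cross-metathesis with 2-methylbut-2-ene (second-generation Grubbs catalyst, CH2Cl2, 40 °C) converts allyl into prenyl and rejoins the route at 9.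

3. Step 16. The acylation may not discriminate cleanly between the equatorial C9 hydroxyl and the neighbouring axial C8 hydroxyl, and an acyl shift from O9 to O8 may occur. The fallback replaces rate discrimination by protection and sets out from alcohol 18. 4-Methoxybenzyl trichloroacetimidate with La(OTf)3 (cat., toluene) should give 3α,9α-bis[(tert-butyldimethylsilyl)oxy]-8α-[(4-methoxybenzyl)oxy]eremophil-11-ene F4. Bu4NF then gives 8α-[(4-methoxybenzyl)oxy]eremophil-11-ene-3α,9α-diol F5, and Steglich esterification with 20 gives 8α-[(4-methoxybenzyl)oxy]eremophil-11-ene-3α,9α-diyl bis(hex-2-ynoate) F6. DDQ in CH2Cl2–pH 7 buffer removes the benzyl ether and rejoins the route at 21.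

**Further compounds**

F1 | step 12 | (2S)-2-[(tert-butyldimethylsilyl)oxy]-2-[(1R,2R,3R,4R)-4-[(tert-butyldimethylsilyl)oxy]-2-(2-chloro-3-methylbut-3-en-1-yl)-2,3-dimethylcyclohexyl]acetaldehyde | C=C(C)C(Cl)C[C@]1(C)[C@@H](C)[C@H](O[Si](C)(C)C(C)(C)C)CC[C@H]1[C@H](O[Si](C)(C)C(C)(C)C)C=O
F2 | step 6 | allyl (3R,4R)-4-[(tert-butyldimethylsilyl)oxy]-2,3-dimethylcyclohex-1-en-1-yl carbonate | C=CCOC(=O)OC1=C(C)[C@@H](C)[C@H](O[Si](C)(C)C(C)(C)C)CC1
F3 | step 6 | (2R,3R,4R)-2-allyl-4-[(tert-butyldimethylsilyl)oxy]-2,3-dimethylcyclohexan-1-one | C=CC[C@]1(C)[C@@H](C)[C@H](O[Si](C)(C)C(C)(C)C)CCC1=O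
F4 | step 16 | 3α,9α-bis[(tert-butyldimethylsilyl)oxy]-8α-[(4-methoxybenzyl)oxy]eremophil-11-ene | C=C(C)[C@@H]1C[C@]2(C)[C@@H](C)[C@H](O[Si](C)(C)C(C)(C)C)CC[C@H]2[C@H](O[Si](C)(C)C(C)(C)C)[C@@H]1OCc1ccc(OC)cc1
F5 | step 16 | 8α-[(4-methoxybenzyl)oxy]eremophil-11-ene-3α,9α-diol | C=C(C)[C@@H]1C[C@]2(C)[C@@H](C)[C@H](O)CC[C@H]2[C@H](O)[C@@H]1OCc1ccc(OC)cc1
F6 | step 16 | 8α-[(4-methoxybenzyl)oxy]eremophil-11-ene-3α,9α-diyl bis(hex-2-ynoate) | C=C(C)[C@@H]1C[C@]2(C)[C@@H](C)[C@H](OC(=O)C#CCCC)CC[C@H]2[C@H](OC(=O)C#CCCC)[C@@H]1OCc1ccc(OC)cc1
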